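J has to meet E first.

    J + E → J.E (k1 = 0.061 L mol⁻¹ s⁻¹, Ea1 = 68.0 kJ mol⁻¹)
    X + J.E → X.J.E (k2 = 11 L mol⁻¹ s⁻¹, Ea2 = 39.0 kJ mol⁻¹)
    X.J.E ⇌ G (K3 = 0.45, k3 = 0.0045 s⁻¹, Ea3 = 92.0 kJ mol⁻¹, ΔH3 = −79.0 kJ mol⁻¹)
    (constants at 25 °C)

| flask | J | E | X | temperature | time | remark |
|---|---|---|---|---|---|---|
| delta | 20 mM | 60.0 mM (fed, over 3.0 min) | 16.0 mM | 25 °C | 8.0 min | all else is in the flask from the start; the feed brings no volume worth counting |
| zeta | 20 mM (fed, over 20 s) | 60.0 mM | 16.0 mM | 25 °C | 8.0 min | all else is in the flask from the start; the feed brings no volume worth counting |
| alpha | 20 mM | 60.0 mM (fed, over 3.0 min) | 16.0 mM |  | 8.0 min | the addition at −15 °C, then warmed to 25 °C; the feed brings no volume worth counting |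
| beta | 20 mM (fed, over 3.0 min) | 60.0 mM | 16.0 mM | 25 °C | 8.0 min | all else is in the flask from the start; the feed brings no volume worth counting |
| eta | 20 mM | 60.0 mM (in portions, 4, over 3.0 min) | 16.0 mM | 25 °C | 8.0 min | first portion at the start, last at 3.0 min |

* which flask leads in amount of X.J.E, in percent of the J charged ("all alike" within 1.5 percentage points) (delta / zeta / alpha / beta / eta / all alike)
* how much X.J.E is there at the end, in percent of the J charged: delta
* how much X.J.E is there at the end, in percent of the J charged: zeta
* how much X.J.E is there at the end, in percent of the J charged: alpha
* how much X.J.E is there at the end, in percent of the J charged: beta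
* how much X.J.E is there at the end, in percent of the J charged: eta

I work with a, the fraction of the charged J left, and not with what is made. At the full charges, the second step's constant times X, 0.176 s⁻¹, stands far above the first step's constant times E, 0.003660 s⁻¹, so while X lasts the first step is the rate-limiting step.

I call contact time the time for which the whole charges of J and E stand together warm, a steady feed or a run of equal portions counting for half its length. In alpha a feed in the cold counts for nothing, which gives 5.00 min. That zero needs an objection: at −15 °C the first step runs at 0.0143 of its constant, so during the feed alpha loses hardly any of its J, and the zero stands.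

My first estimate for alpha, with E held at its charge, is a = 33.4 %. But E is used up with J, so its fraction e is one minus 0.333 times the J gone. Integrating with that, the logarithm of e over a grows at the first step's constant times the excess of E over J, which raises alpha's a to 38.2 %. Delta, beta and eta have 6.50 min of contact and a = 29.5 %, while zeta has 7.83 min and a = 23.7 %.

Does X, the limiting reagent, stop this first? Its charge is 80.0 % of J's, and zeta's 76.3 % of J gone stays below that. Nor does all that is made stay X.J.E, since the exchange with G relaxes in 1.15 min and leaves a share of 69.0 %. I leave uncounted the J held as J.E and the lag of G, which pull opposite ways. So I commit to 48.6 % for delta, beta and eta, 42.6 % for alpha, and 52.6 % for zeta, which leads.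

The forecast also names zeta, with 51 %, and gives delta 48.2 %, beta 48.6 %, eta 48.2 % and alpha 43.5 %, holding that “each flask's yield depends mainly on its time-integrated E exposure”. My zeta stands above its figure and my alpha below.

The flasks give zeta the lead with 51.9 %, then delta 48.8 %, eta 48.7 %, beta 48.6 % and alpha 44.1 %. Alpha still holds 99.5 % of its J when its feed ends at 3.00 min, and 38.1 % at 8.00 min. A neighbour like alpha but with 15 mM of E has the same contact time, 5.00 min, and its excess of E over J is negative, so the same reckoning gives a = 79.2 %; that flask holds 79.2 % of its J at 8.00 min.

The numbers are those of an exercise; the rest is arithmetic.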